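## The problem

The target 16 is a 1,2,4-trisubstituted benzene with an oxirane at C1, an aryl ester oxygen at C2 and an acyloxymethyl group at C4. Thymol numbering is used for the side chains: C7 is the benzylic CH2, C8 the fully substituted oxirane carbon, C9 the oxirane CH2 and C10 the acetoxymethyl carbon. Three different acyl groups sit on three different oxygens (angelate on the phenol, (R)-2-methylbutanoate on C7–O, acetate on C10–O), and each must be placed without exchange. There are two stereocentres: the α-carbon of the 2-methylbutanoate, which can be bought, and C8 (R). They are too far apart to control each other, so C8 must be set by a catalyst or reagent. The oxirane is tertiary, benzylic and ortho to an oxygen donor: it ionises under acid, and a free ortho phenol activates it by hydrogen bonding or, as phenoxide, can expel the oxirane oxygen to give an ortho-quinone methide. The aryl angelate is an active ester with a Z double bond that isomerises to the tiglate under nucleophilic catalysis or acid. An alkoxide on C8 or C10 would take its acyl group through a six- or seven-membered transition state, so no alkoxide may be generated beside it.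

The feature that opens the problem is that C8 carries two CH2–O arms, C9 (in the oxirane ring) and C10 (the acetate), which differ only in what their oxygen is bound to. Tying C9 and C10 through one oxygen turns C8 into C3 of an oxetane ring with two identical arms: it is no longer a stereocentre, and the ring holds about 25 kcal/mol of strain.

## Retrosynthesis

**16 ⇒ 13 + 14 (through 15).** The phenol O–acyl bond is cut first. The aryl angelate is the most fragile group, both as an acyl donor and as a Z-alkene, and it cannot coexist with the alkoxide needed to close the oxirane. Cutting either of the other esters first would leave it exposed to more chemistry. The forward step asks for acylation of phenol 13 without nucleophilic catalyst, using angelic anhydride 15 made in the flask from angelic acid 14.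

**13 ⇒ 12.** The phenol O–allyl bond is cut. The phenol must be an ether while the oxirane is closed, because a phenoxide would alkylate on C9 and an aryl ester would migrate. An allyl ether is chosen over acid-labile or hydrogenolysable groups because it leaves under neutral conditions with zerovalent palladium, which neither the oxirane nor the benzylic ester tolerates acid or hydrogen for.

**12 ⇒ 9 (through 10 and 11).** The C9–O bond of the oxirane is cut and the acetyl is moved back from C10–O to C8–O. The precursor 9 has a bromide on C9, a silyl ether on C10–O and the acetate on the tertiary oxygen. Compared with closing to a glycidol and then acetylating, this saves a step: the group that protects the tertiary oxygen in the key step becomes the C10 acetate. The forward reaction needs a 1,2 acyl shift (alkoxide 10 to alkoxide 11) followed by 3-exo-tet closure, with no bond to C8 broken.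

**9 ⇒ 8.** C9 is rejoined to the oxygen on C10 to give the oxetane 8. This cut removes the C8 stereocentre altogether, and the precursor has neither the bromide nor the differentiated arms. The forward reaction must open one of two equivalent C–O bonds under catalyst control and deliver C9 as an electrophile and C10–O as a masked nucleophile in one event. Cutting the oxirane back to an alkene or a ketone would instead leave the stereocentre to be made on an open chain.

**8 ⇒ 4 + 5 (through 6 and 7).** The aryl–C8 bond is cut to an aryl nucleophile and commercial oxetan-3-one 5. The fully substituted carbon is made in the one C–C bond-forming step of the route, and the alkoxide 7 formed by the addition of arylmagnesium 6 is acetylated in the flask. The forward reaction must make 6 from iodide 4 without touching the ester.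

**4 ⇒ 2 + 3; 2 ⇒ 1.** The benzylic ester and the allyl ether are cut to 5-(hydroxymethyl)-2-iodophenol 1, allyl bromide and (R)-2-methylbutanoic acid 3. The chiral acid is put on early because the alcohol is free at that point and nothing else competes.

## Roads not taken

**Alternative 1:** Both C–O bonds of the oxirane are cut to the 2-aryl allylic alcohol A1. The forward key step is a Sharpless asymmetric epoxidation to glycidol A2, followed by acetylation to 16. This is the route most chemists would draw first.
- A1 needs a cross-coupling with a 2-metallated allyl alcohol that must itself be prepared.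
- The product A2 is a tertiary benzylic epoxide formed while bound to Lewis-acidic tetravalent titanium, the situation in which such glycidols open at C8.
- Ti(OiPr)4 is a transesterification catalyst, and the aryl angelate of A1 is an active ester.
- The stereocentre is set last, on the most valuable intermediate.
- The chosen plan builds C8 from oxetan-3-one in one step and sets it at −78 °C without a Lewis-acidic metal.

**Alternative 2:** The C8–C9 and C9–O bonds are cut to the α-acetoxy aryl ketone A3. The forward key step is a catalytic asymmetric Corey–Chaykovsky methylene transfer from a sulfur ylide.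
- The ylide is a strong base and nucleophile, and A3 has an acidic CH2 between a carbonyl and an acetoxy group, so enolisation and acetyl loss compete with addition.
- Catalysts for this transfer distinguish a small from a large ketone substituent; here both (an ortho-substituted arene and CH2OAc) are large and coordinating.
- The step count is similar, but the risk lies in a step with no strain to drive it.

**Alternative 3:** The same hidden symmetry is used in open-chain form: the oxirane and the acetate are cut back to the 2-aryl glycerol A4. The forward key step is a desymmetrising monosulfonylation with a divalent copper bis(oxazoline) catalyst to monotosylate A5, followed by acetylation and ring closure.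
- A4 takes longer to make (aryl addition to a protected dihydroxyacetone, then acidic deprotection) and carries three free hydroxyls.
- After desymmetrisation the two arms must still be differentiated in separate steps.
- Monoacylated derivatives of A4 can racemise by acyl migration between the two primary oxygens.
- The oxetane opening turns C9 into a bromide and keeps C10–O as oxygen in one strain-driven event, and its mis-closure only regenerates 8.

Key step: step 4

Remark: 5-(hydroxymethyl)-2-iodophenol, (R)-2-methylbutanoic acid, oxetan-3-one and angelic acid are taken as catalogue compounds.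

Remark: the sense of induction of the squaramide on this substrate is not assumed; the antipode that gives (S)-9 is used, to be assigned by correlation of 12 with material from the titanium tartrate route described under the fallbacks.

## Route

Step 1
Reactants: 1 5-(hydroxymethyl)-2-iodophenol
Product: 2 [4-iodo-3-(prop-2-enyloxy)phenyl]methanol
Conditions: allyl bromide, K2CO3, acetone, reflux
Reagents that add atoms: allyl bromide, C=CCBr
Why: Williamson etherification; K2CO3 deprotonates the phenol but not the benzylic alcohol, so only the phenol oxygen is allylated; no stereocentre is involved.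

Step 2
Reactants: 2 [4-iodo-3-(prop-2-enyloxy)phenyl]methanol; 3 (R)-2-methylbutanoic acid
Product: 4 [4-iodo-3-(prop-2-enyloxy)phenyl]methyl (2R)-2-methylbutanoate
Conditions: DCC, DMAP (cat.), CH2Cl2, 0 °C to rt
Reagents that add atoms: none
Why: Steglich esterification of an unhindered primary alcohol; the acid has no α-heteroatom, so at 0 °C with little DMAP the α-stereocentre should be carried over unchanged from 3.

Step 3
Reactants: 4 [4-iodo-3-(prop-2-enyloxy)phenyl]methyl (2R)-2-methylbutanoate; 5 oxetan-3-one
Product: 8 [4-(3-acetoxyoxetan-3-yl)-3-(prop-2-enyloxy)phenyl]methyl (2R)-2-methylbutanoate, via arylmagnesium chloride 6 (not isolated), via chloromagnesium oxetanolate 7 (not isolated)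
Conditions: iPrMgCl·LiCl, THF, −30 °C; 5, −78 °C; Ac2O, −78 °C to rt
Reagents that add atoms: acetic anhydride, CC(=O)OC(C)=O
Why: Iodine–magnesium exchange, helped by the ortho allyloxy group, should be faster at low temperature than attack on the α-branched ester; 6 adds 1,2 to the strained ketone 5 and alkoxide 7 is acetylated in the flask, which places the future C10 acetate; C8 has two identical arms in 8, so no stereocentre is formed.

Step 4
Reactants: 8 [4-(3-acetoxyoxetan-3-yl)-3-(prop-2-enyloxy)phenyl]methyl (2R)-2-methylbutanoate
Product: 9 [4-[(2S)-2-acetoxy-1-bromo-3-(trimethylsilyloxy)propan-2-yl]-3-(prop-2-enyloxy)phenyl]methyl (2R)-2-methylbutanoate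
Conditions: TMSBr, chiral tert-leucine 2-arylpyrrolidine amide squaramide (cat.), t-BuOMe, −78 °C
Reagents that add atoms: bromotrimethylsilane, C[Si](C)(C)Br
Why: The squaramide binds the bromide of TMSBr through its two N–H bonds and so raises the Lewis acidity at silicon; the oxetane oxygen of 8 is silylated and the silyloxetanium ion stays paired with the catalyst-bound bromide. Bromide is then delivered in an SN2 step to one of the two CH2 groups on C8 with cleavage of its C–O bond, and release of about 25 kcal/mol of ring strain makes this irreversible. The closest known reaction type is the chiral squaramide (hydrogen-bond-donor) catalysed enantioselective addition of TMSBr to 3-substituted and 3,3-disubstituted oxetanes, which accepts oxygen substituents at C3. No ring is closed; the four-membered ring is opened. The one new stereocentre, C8, is controlled by the catalyst alone, through its choice between two CH2–O bonds that differ only by the remote ester stereocentre, and the catalyst antipode is chosen to give (S)-9. The step needs selectivity between these two arms, which the catalyst can read because C8 carries two very different groups (a flat ortho-substituted arene that can stack on the catalyst aryl group, and an acetoxy group), and it needs the oxetane to react in preference to the carbonyl oxygens, which the ring strain secures because silylation of an ester is reversible and leads nowhere. Low temperature and a weakly polar ether solvent should hold back both the uncatalysed opening and ionisation of the tertiary acetate. Because the ester stereocentre is already present, a wrong choice of arm gives a diastereomer of 9 and not its enantiomer.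

Step 5
Reactants: 9 [4-[(2S)-2-acetoxy-1-bromo-3-(trimethylsilyloxy)propan-2-yl]-3-(prop-2-enyloxy)phenyl]methyl (2R)-2-methylbutanoate
Product: 12 [4-[(2R)-2-(acetoxymethyl)oxiran-2-yl]-3-(prop-2-enyloxy)phenyl]methyl (2R)-2-methylbutanoate, via primary alkoxide 10 (not isolated), via tertiary alkoxide 11 (not isolated)
Conditions: TBAF, THF, −20 to 0 °C
Reagents that add atoms: none
Why: Fluoride removes the primary TMS group; alkoxide 10 takes the acetyl from the hindered tertiary oxygen through a five-membered tetrahedral intermediate (1,2 O-to-O acyl shift), and the freed tertiary alkoxide 11 closes by 3-exo-tet Williamson displacement of bromide at C9. No bond to C8 is broken, so its configuration is kept and the descriptor changes from S to R only through the change of priorities; the one competing closure, 4-exo-tet from 10, returns 8.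

Step 6
Reactants: 12 [4-[(2R)-2-(acetoxymethyl)oxiran-2-yl]-3-(prop-2-enyloxy)phenyl]methyl (2R)-2-methylbutanoate
Product: 13 [4-[(2R)-2-(acetoxymethyl)oxiran-2-yl]-3-hydroxyphenyl]methyl (2R)-2-methylbutanoate
Conditions: Pd(PPh3)4 (cat.), PhNHMe, THF, rt
Reagents that add atoms: none
Why: Tsuji–Trost deallylation; zerovalent palladium ionises the allyl aryl ether and N-methylaniline takes up the allyl group under neutral conditions, to which the non-allylic oxirane and the alkyl esters should be inert; 13 is used at once.

Step 7
Reactants: 13 [4-[(2R)-2-(acetoxymethyl)oxiran-2-yl]-3-hydroxyphenyl]methyl (2R)-2-methylbutanoate; 14 angelic acid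
Product: 16 [4-[(2R)-2-(acetoxymethyl)oxiran-2-yl]-3-[(2Z)-2-methylbut-2-enoyl]oxyphenyl]methyl (2R)-2-methylbutanoate, via angelic anhydride 15 (not isolated)
Conditions: 14, DCC (0.5 equiv), CH2Cl2, 0 °C, filter; then 13, Cs2CO3, MeCN, 0 °C
Reagents that add atoms: none
Why: Carbodiimide dehydration gives anhydride 15 without acid or nucleophilic catalyst, so the Z geometry of 14 should be kept; the phenol is acylated under mild carbonate conditions without DMAP, which would isomerise the angelate by conjugate addition and elimination, and the phenoxide is acylated faster than it can act on the oxirane.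

## Compound list

1 | 5-(hydroxymethyl)-2-iodophenol | OCc1ccc(I)c(O)c1 | starting material
2 | [4-iodo-3-(prop-2-enyloxy)phenyl]methanol | OCc1ccc(I)c(OCC=C)c1 | intermediate
3 | (R)-2-methylbutanoic acid | CC[C@@H](C)C(O)=O | starting material
4 | [4-iodo-3-(prop-2-enyloxy)phenyl]methyl (2R)-2-methylbutanoate | CC[C@@H](C)C(=O)OCc1ccc(I)c(OCC=C)c1 | intermediate
5 | oxetan-3-one | O=C1COC1 | starting material
6 | {4-[((2R)-2-methylbutanoyl)oxymethyl]-2-(prop-2-enyloxy)phenyl}magnesium chloride | CC[C@@H](C)C(=O)OCc1ccc([Mg]Cl)c(OCC=C)c1 | intermediate
7 | chloromagnesium 3-{4-[((2R)-2-methylbutanoyl)oxymethyl]-2-(prop-2-enyloxy)phenyl}oxetan-3-olate | CC[C@@H](C)C(=O)OCc1ccc(c(OCC=C)c1)C1(O[Mg]Cl)COC1 | intermediate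
8 | [4-(3-acetoxyoxetan-3-yl)-3-(prop-2-enyloxy)phenyl]methyl (2R)-2-methylbutanoate | CC[C@@H](C)C(=O)OCc1ccc(c(OCC=C)c1)C1(OC(C)=O)COC1 | intermediate
9 | [4-[(2S)-2-acetoxy-1-bromo-3-(trimethylsilyloxy)propan-2-yl]-3-(prop-2-enyloxy)phenyl]methyl (2R)-2-methylbutanoate | CC[C@@H](C)C(=O)OCc1ccc(c(OCC=C)c1)[C@](OC(C)=O)(CO[Si](C)(C)C)CBr | intermediate
10 | tetrabutylammonium (2S)-2-acetoxy-3-bromo-2-{4-[((2R)-2-methylbutanoyl)oxymethyl]-2-(prop-2-enyloxy)phenyl}propan-1-olate | CC[C@@H](C)C(=O)OCc1ccc(c(OCC=C)c1)[C@](OC(C)=O)(C[O-])CBr.CCCC[N+](CCCC)(CCCC)CCCC | intermediate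
11 | tetrabutylammonium (2S)-1-acetoxy-3-bromo-2-{4-[((2R)-2-methylbutanoyl)oxymethyl]-2-(prop-2-enyloxy)phenyl}propan-2-olate | CC[C@@H](C)C(=O)OCc1ccc(c(OCC=C)c1)[C@]([O-])(COC(C)=O)CBr.CCCC[N+](CCCC)(CCCC)CCCC | intermediate
12 | [4-[(2R)-2-(acetoxymethyl)oxiran-2-yl]-3-(prop-2-enyloxy)phenyl]methyl (2R)-2-methylbutanoate | CC[C@@H](C)C(=O)OCc1ccc(c(OCC=C)c1)[C@]1(COC(C)=O)CO1 | intermediate
13 | [4-[(2R)-2-(acetoxymethyl)oxiran-2-yl]-3-hydroxyphenyl]methyl (2R)-2-methylbutanoate | CC[C@@H](C)C(=O)OCc1ccc(c(O)c1)[C@]1(COC(C)=O)CO1 | intermediate
14 | angelic acid, (2Z)-2-methylbut-2-enoic acid | C/C=C(/C)C(=O)O | starting material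
15 | angelic anhydride, (2Z)-2-methylbut-2-enoic anhydride | C/C=C(/C)C(=O)OC(=O)/C(C)=C\C | intermediate
16 | [4-[(2R)-2-(acetoxymethyl)oxiran-2-yl]-3-[(2Z)-2-methylbut-2-enoyl]oxyphenyl]methyl (2R)-2-methylbutanoate | C/C=C(/C)C(=O)Oc1cc(COC(=O)[C@H](C)CC)ccc1[C@]1(COC(C)=O)CO1 | target

## Step count and risk

Total steps: 7. Longest linear sequence: 7 steps (1 to 16).

**Step 4 (key step).**
- What may go wrong: poor discrimination between the two CH2–O bonds, since an ortho-substituted arene together with an acetoxy group at C8 is a new combination for this catalyst class. Two processes could bypass the catalyst: ionisation of the tertiary benzylic acetate by the silyl Lewis acid, and opening of the silyloxetanium ion by the neighbouring acetate carbonyl.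
- Fallback: set out from iodide 4. Stille coupling with 2-(tributylstannyl)prop-2-en-1-ol (Pd(PPh3)4, CuI, CsF, DMF) should give [4-(3-hydroxyprop-1-en-2-yl)-3-(prop-2-enyloxy)phenyl]methyl (2R)-2-methylbutanoate F1. Sharpless asymmetric epoxidation of F1 (Ti(OiPr)4, L-(+)-diethyl tartrate, t-BuOOH, 4 Å sieves, CH2Cl2, −20 °C) should give, by the usual facial rule for 2-substituted allylic alcohols, [4-[(2S)-2-(hydroxymethyl)oxiran-2-yl]-3-(prop-2-enyloxy)phenyl]methyl (2R)-2-methylbutanoate F2. Acetylation (Ac2O, pyridine) returns to the route at 12.

**Step 6.**
- What may go wrong: once the ortho phenol is free, the oxirane may open or lose configuration, through hydrogen-bond activation of the oxirane oxygen and reversible ortho-quinone methide formation. In the following acylation the angelate may isomerise to the tiglate if the phenol is slow to react.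
- Fallback: set out from 12 and do not liberate the phenol. Palladium-catalysed hydrostannolysis (Bu3SnH, Pd(PPh3)4, CH2Cl2) should give [4-[(2R)-2-(acetoxymethyl)oxiran-2-yl]-3-(tributylstannyloxy)phenyl]methyl (2R)-2-methylbutanoate F3, a covalent tin phenoxide. This is acylated in the same flask with anhydride 15 (prepared as in step 7) and comes back to the route at 16.

**Step 5.**
- What may go wrong: if the acyl shift is slower than expected, alkoxide 10 re-closes to the oxetane or the acetate is cleaved by the basic fluoride, and the cascade stalls before the oxirane forms.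
- Fallback: set out from alkoxide 7 and take the acetyl out of the sequence.
  - Aqueous NH4Cl quench gives [4-(3-hydroxyoxetan-3-yl)-3-(prop-2-enyloxy)phenyl]methyl (2R)-2-methylbutanoate F4.
  - N-(trimethylsilyl)imidazole gives [3-(prop-2-enyloxy)-4-(3-trimethylsilyloxyoxetan-3-yl)phenyl]methyl (2R)-2-methylbutanoate F5.
  - The same squaramide-catalysed TMSBr opening should give [4-[(2S)-1-bromo-2,3-bis(trimethylsilyloxy)propan-2-yl]-3-(prop-2-enyloxy)phenyl]methyl (2R)-2-methylbutanoate F6.
  - TBAF removes both silyl groups and closes the oxirane to [4-[(2S)-2-(hydroxymethyl)oxiran-2-yl]-3-(prop-2-enyloxy)phenyl]methyl (2R)-2-methylbutanoate F2.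
  - Ac2O and pyridine return to the route at 12.
  
  This variant also removes the acetate from the key step, should ionisation or participation be the cause of trouble there.

**Step 3.**
- What may go wrong: the isopropyl or aryl magnesium reagent may attack the ester before exchange and addition are complete, since exchange on an electron-rich ring is slow, or the hindered magnesium alkoxide may be acetylated incompletely.
- Fallback: set out from 2 and form the C–C bond before the ester is present. Deprotonation with MeMgCl, exchange with iPrMgCl·LiCl and addition to 5 should give 3-[4-(hydroxymethyl)-2-(prop-2-enyloxy)phenyl]oxetan-3-ol F7. Steglich esterification of its primary alcohol with 3 (DCC, DMAP) gives [4-(3-hydroxyoxetan-3-yl)-3-(prop-2-enyloxy)phenyl]methyl (2R)-2-methylbutanoate F4. Acetylation of the tertiary alcohol (Ac2O, Et3N, DMAP) comes back to the route at 8.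

## Further compounds

F1 | step 4 | [4-(3-hydroxyprop-1-en-2-yl)-3-(prop-2-enyloxy)phenyl]methyl (2R)-2-methylbutanoate | CC[C@@H](C)C(=O)OCc1ccc(c(OCC=C)c1)C(=C)CO
F2 | step 4 | [4-[(2S)-2-(hydroxymethyl)oxiran-2-yl]-3-(prop-2-enyloxy)phenyl]methyl (2R)-2-methylbutanoate | CC[C@@H](C)C(=O)OCc1ccc(c(OCC=C)c1)[C@]1(CO)CO1
F3 | step 6 | [4-[(2R)-2-(acetoxymethyl)oxiran-2-yl]-3-(tributylstannyloxy)phenyl]methyl (2R)-2-methylbutanoate | CC[C@@H](C)C(=O)OCc1ccc(c(O[Sn](CCCC)(CCCC)CCCC)c1)[C@]1(COC(C)=O)CO1
F4 | step 5 | [4-(3-hydroxyoxetan-3-yl)-3-(prop-2-enyloxy)phenyl]methyl (2R)-2-methylbutanoate | CC[C@@H](C)C(=O)OCc1ccc(c(OCC=C)c1)C1(O)COC1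
F5 | step 5 | [3-(prop-2-enyloxy)-4-(3-trimethylsilyloxyoxetan-3-yl)phenyl]methyl (2R)-2-methylbutanoate | CC[C@@H](C)C(=O)OCc1ccc(c(OCC=C)c1)C1(O[Si](C)(C)C)COC1
F6 | step 5 | [4-[(2S)-1-bromo-2,3-bis(trimethylsilyloxy)propan-2-yl]-3-(prop-2-enyloxy)phenyl]methyl (2R)-2-methylbutanoate | CC[C@@H](C)C(=O)OCc1ccc(c(OCC=C)c1)[C@](O[Si](C)(C)C)(CO[Si](C)(C)C)CBr
F7 | step 3 | 3-[4-(hydroxymethyl)-2-(prop-2-enyloxy)phenyl]oxetan-3-ol | OCc1ccc(c(OCC=C)c1)C1(O)COC1
A1 | alternative 1 | [4-(3-hydroxyprop-1-en-2-yl)-3-[(2Z)-2-methylbut-2-enoyl]oxyphenyl]methyl (2R)-2-methylbutanoate | C/C=C(/C)C(=O)Oc1cc(COC(=O)[C@H](C)CC)ccc1C(=C)CO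
A2 | alternative 1 | [4-[(2S)-2-(hydroxymethyl)oxiran-2-yl]-3-[(2Z)-2-methylbut-2-enoyl]oxyphenyl]methyl (2R)-2-methylbutanoate | C/C=C(/C)C(=O)Oc1cc(COC(=O)[C@H](C)CC)ccc1[C@]1(CO)CO1
A3 | alternative 2 | [4-(2-acetoxyacetyl)-3-(prop-2-enyloxy)phenyl]methyl (2R)-2-methylbutanoate | CC[C@@H](C)C(=O)OCc1ccc(c(OCC=C)c1)C(=O)COC(C)=O
A4 | alternative 3 | [3-(prop-2-enyloxy)-4-(1,2,3-trihydroxypropan-2-yl)phenyl]methyl (2R)-2-methylbutanoate | CC[C@@H](C)C(=O)OCc1ccc(c(OCC=C)c1)C(O)(CO)CO
A5 | alternative 3 | [4-[(2S)-1,2-dihydroxy-3-(4-methylphenyl)sulfonyloxypropan-2-yl]-3-(prop-2-enyloxy)phenyl]methyl (2R)-2-methylbutanoate | CC[C@@H](C)C(=O)OCc1ccc(c(OCC=C)c1)[C@](O)(CO)COS(=O)(=O)c1ccc(C)cc1
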